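**Assumption:** the target has no stereocentre and is achiral, so the "single enantiomer" is the compound itself and no stereocontrol is needed. Ring letters: ring A = 5-hydroxy-1,3-phenylene, ring B = 2,4,6-trihydroxyphenyl on ring A, ring C = 2,6-dihydroxy-1,4-phenylene, ring D = terminal 2,4,6-trihydroxyphenyl.

## Retrosynthetic overview

1. The target is a linear triether, ring B–O–ring A–O–ring C–O–ring D. No ring is constructed; all four benzene rings are bought and only joined through oxygen.
2. Last disconnection: nine O–CH3 bonds (global demethylation of the nonamethyl ether).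
3. Key disconnection: both terminal aryl C–O bonds (ring B–O and ring D–O) at once, giving a ring A–O–ring C bisphenol and two 2,4,6-trimethoxyphenyl cation equivalents carried by one symmetric diaryliodonium salt.
4. The two phenolic C–O bonds of the bisphenol come from a sterically steered double C–H borylation/oxidation of the ring A–O–ring C diaryl ether.
5. The central C–O bond comes from an Ullmann coupling of 2,6-dimethoxyphenol with 3-bromoanisole. Order of joining: A–C first, then B and D together.

## Route

Step 1
Reactants: 1 2,6-dimethoxyphenol; 2 3-bromoanisole (1-bromo-3-methoxybenzene)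
Product: 3 1,3-dimethoxy-2-(3-methoxyphenoxy)benzene
Conditions: CuI (10 mol%), picolinic acid (20 mol%), K3PO4 (2 equiv), DMSO, 90 °C, Ar
Reagents that add atoms: none
Why: Ullmann diaryl ether synthesis; the picolinate-ligated copper catalyst tolerates the 2,6-disubstituted phenoxide, the aryl bromide has no ortho substituent, and no stereocentre is formed.

Step 2
Reactants: 3 1,3-dimethoxy-2-(3-methoxyphenoxy)benzene
Product: 5 3-(4-hydroxy-2,6-dimethoxyphenoxy)-5-methoxyphenol, via bis(pinacol boronate) 4 (not isolated)
Conditions: [Ir(OMe)(cod)]2 (2 mol%), 4,4'-di-tert-butyl-2,2'-bipyridine (4 mol%), B2pin2 (2.4 equiv), THF, 80 °C; volatiles removed in vacuo; then KHSO5 (as 2KHSO5·KHSO4·K2SO4, 5 equiv), acetone/H2O, 0 °C to rt, 15 min; NaHSO3 quench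
Reagents that add atoms: bis(pinacolato)diboron, CC1(C)OB(OC1(C)C)B1OC(C)(C)C(C)(C)O1 (boron of intermediate 4 only); potassium peroxymonosulfate KHSO5, [K+].[O-]S(=O)(=O)OO (the two new phenol oxygens of 5)
Why: Sterically governed Ir-catalysed C–H borylation (Hartwig–Miyaura type) takes the only two C–H bonds without an ortho substituent (C5 of ring A, C4 of ring C), and peroxide oxidation then converts each C–B bond into C–OH at the same position by a boron-to-oxygen 1,2-shift.

Step 3
Reactants: 6 2-iodo-1,3,5-trimethoxybenzene; 7 1,3,5-trimethoxybenzene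
Product: 9 bis(2,4,6-trimethoxyphenyl)iodonium 4-methylbenzenesulfonate, via hydroxy(tosyloxy)iodoarene 8 (not isolated)
Conditions: mCPBA (1.1 equiv), TsOH·H2O (1.05 equiv), MeCN, 0 °C to rt, 30 min; then 7 (1.05 equiv), rt, 15 min; precipitation with Et2O
Reagents that add atoms: 4-methylbenzenesulfonic acid monohydrate, Cc1ccc(S(=O)(=O)O)cc1.O (tosylate counter-ion of 9); 3-chloroperoxybenzoic acid, OOC(=O)c1cccc(Cl)c1 (hydroxyl oxygen of intermediate 8 only)
Why: One-pot diaryliodonium synthesis: peracid oxidation of the aryl iodide to a Koser-type trivalent-iodine species, then electrophilic aromatic substitution on 7, whose three C–H positions are equivalent so only one isomer can form.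

Step 4
Reactants: 5 3-(4-hydroxy-2,6-dimethoxyphenoxy)-5-methoxyphenol; 9 bis(2,4,6-trimethoxyphenyl)iodonium 4-methylbenzenesulfonate (2.6 equiv)
Product: 10 2-[3-methoxy-5-(2,4,6-trimethoxyphenoxy)phenoxy]-1,3-dimethoxy-5-(2,4,6-trimethoxyphenoxy)benzene
Conditions: Cu(MeCN)4PF6 (10 mol%), K3PO4 (4 equiv), MeCN/toluene 1:1, 60 °C, Ar, dark
Reagents that add atoms: none
Why: Proposed new method: 9 carries only 2,4,6-trimethoxyphenyl groups on trivalent iodine, so the aryl group that is normally the non-transferred spectator of aryl(2,4,6-trimethoxyphenyl)iodonium salts is the only one that can be delivered; monovalent copper should cleave one C–I bond (oxidative addition, or electron transfer and radical rebound, helped by an ortho-methoxy oxygen) to a trivalent aryl-copper species that binds each phenoxide of 5 and forms the C–O bond by reductive elimination, releasing 6, while C-arylation is disfavoured because every nucleophilic ring carbon of 5 is flanked by two substituents and would give a tetra-ortho-substituted biaryl; the closest known reaction types are the O-arylation of phenols with diaryliodonium salts (metal-free ligand coupling or copper-catalysed) and the forced transfer of hindered aryl groups from symmetric dimesityliodonium salts, but transfer of a 2,4,6-trimethoxyphenyl group from iodine to a phenol oxygen has not been shown.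

Step 5
Reactants: 10 2-[3-methoxy-5-(2,4,6-trimethoxyphenoxy)phenoxy]-1,3-dimethoxy-5-(2,4,6-trimethoxyphenoxy)benzene
Product: 11 2-[3-hydroxy-5-(2,4,6-trihydroxyphenoxy)phenoxy]-5-(2,4,6-trihydroxyphenoxy)benzene-1,3-diol
Conditions: BBr3 (20 equiv), CH2Cl2, −78 °C to rt, 24 h, Ar; then H2O, 0 °C; degassed solvents, Sephadex LH-20 (MeOH)
Reagents that add atoms: none
Why: Lewis-acid aryl methyl ether cleavage (BBr3 demethylation): bromide removes each methyl group by SN2 from the boron-complexed oxygen, whereas the aryl–O–aryl bonds have no sp3 carbon to attack and survive; 11 has no stereocentre.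

## Compound list

1 | 2,6-dimethoxyphenol | COc1cccc(OC)c1O | starting material
2 | 3-bromoanisole | COc1cccc(Br)c1 | starting material
3 | 1,3-dimethoxy-2-(3-methoxyphenoxy)benzene | COc1cccc(Oc2c(OC)cccc2OC)c1 | intermediate
4 | 2-[3-methoxy-5-[2,6-dimethoxy-4-(4,4,5,5-tetramethyl-1,3,2-dioxaborolan-2-yl)phenoxy]phenyl]-4,4,5,5-tetramethyl-1,3,2-dioxaborolane (bis(pinacol boronate), not isolated) | COc1cc(Oc2c(OC)cc(B3OC(C)(C)C(C)(C)O3)cc2OC)cc(B2OC(C)(C)C(C)(C)O2)c1 | intermediate
5 | 3-(4-hydroxy-2,6-dimethoxyphenoxy)-5-methoxyphenol | COc1cc(O)cc(Oc2c(OC)cc(O)cc2OC)c1 | intermediate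
6 | 2-iodo-1,3,5-trimethoxybenzene | COc1cc(OC)c(I)c(OC)c1 | starting material
7 | 1,3,5-trimethoxybenzene | COc1cc(OC)cc(OC)c1 | starting material
8 | 2-[hydroxy(tosyloxy)iodo]-1,3,5-trimethoxybenzene (not isolated) | COc1cc(OC)c(I(O)OS(=O)(=O)c2ccc(C)cc2)c(OC)c1 | intermediate
9 | bis(2,4,6-trimethoxyphenyl)iodonium 4-methylbenzenesulfonate | COc1cc(OC)c([I+]c2c(OC)cc(OC)cc2OC)c(OC)c1.Cc1ccc(S(=O)(=O)[O-])cc1 | intermediate
10 | 2-[3-methoxy-5-(2,4,6-trimethoxyphenoxy)phenoxy]-1,3-dimethoxy-5-(2,4,6-trimethoxyphenoxy)benzene (nonamethyl ether of the target) | COc1cc(Oc2c(OC)cc(OC)cc2OC)cc(Oc2c(OC)cc(Oc3c(OC)cc(OC)cc3OC)cc2OC)c1 | intermediate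
11 | 2-[3-hydroxy-5-(2,4,6-trihydroxyphenoxy)phenoxy]-5-(2,4,6-trihydroxyphenoxy)benzene-1,3-diol (CNP0159471.0) | Oc1cc(Oc2c(O)cc(O)cc2O)cc(Oc2c(O)cc(Oc3c(O)cc(O)cc3O)cc2O)c1 | target

## Step count and risks

Total step count: 5. Longest linear sequence: 4 (steps 1, 2, 4, 5); step 3 is a one-step side branch that makes the aryl donor. The two equivalents of 6 released in step 4 can be recovered and returned to step 3.

**Most likely to fail: step 4 (the proposed new step).** The electron-rich, doubly ortho-substituted aryl group may transfer too slowly, so that oxidation of the phenoxides of 5 by 9 or by the copper catalyst takes over, or mono-arylation stalls. The fallback sets out from 5 and comes back at 10 by a known Ullmann diaryl ether synthesis with the commercial aryl iodide 6 as electrophile (6 3 equiv, CuI 20 mol%, picolinic acid 40 mol%, K3PO4, DMSO, 110 °C, Ar). This swaps the iodonium donor for a classical aryl halide coupling, removes the need for step 3, and makes no compound outside the list (F0).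

**Second: step 3.** The peracid may oxidise the very electron-rich ring of 6, or intermediate 8 may arylate unreacted 6 at its free ring positions instead of waiting for 7. The fallback sets out from 6 and separates oxidation from arylation. Compound 6 is oxidised with NaBO3·4H2O in acetic acid at 45 °C to the isolable 2-(diacetoxyiodo)-1,3,5-trimethoxybenzene F1. F1 is then condensed with 7 and TsOH·H2O (1 equiv) in 2,2,2-trifluoroethanol at rt, so no oxidant ever meets 7 or the product, and the route is rejoined at 9.

**Third: step 5.** Nine ether cleavages on one molecule may stop at partially methylated mixtures, and free 11 is air-sensitive and hard to purify. The fallback sets out from 10 and uses a hard-acid/soft-nucleophile cleavage (AlCl3, EtSH, CH2Cl2, 0 °C to rt). The crude polyphenol is peracetylated directly (Ac2O, pyridine) to the stable, chromatographable nonaacetate of 11 F2. After purification, F2 is deacetylated (catalytic NaOMe, degassed MeOH, Ar, then acidic resin) to come back at 11.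

## Further compounds

F0 | step 4 | none | none
F1 | step 3 | 2-(diacetoxyiodo)-1,3,5-trimethoxybenzene | COc1cc(OC)c(I(OC(C)=O)OC(C)=O)c(OC)c1
F2 | step 5 | nonaacetate of 11, 2-[3-acetoxy-5-(2,4,6-triacetoxyphenoxy)phenoxy]-5-(2,4,6-triacetoxyphenoxy)-1,3-phenylene diacetate | CC(=O)Oc1cc(Oc2c(OC(C)=O)cc(OC(C)=O)cc2OC(C)=O)cc(Oc2c(OC(C)=O)cc(Oc3c(OC(C)=O)cc(OC(C)=O)cc3OC(C)=O)cc2OC(C)=O)c1
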